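**Plan**
1. Atom labels follow the target: C1 lactone carbonyl, C2, C3 (CH–OO), C4 (Me, lactone O), C5, C6 (Me, OO), C7–C12 chain CH2, C13=C14–C15=C16–Ph.
2. Retrosynthesis cuts C13=C14 (HWE), C7–C8 (Wittig, then diimide), the lactone O–C1 bond, C3–H, then both peroxide bonds C6–O and C3–O in one step (epoxide + ketone + H2O2), then C2–C3 (Claisen) and C4–C5 (enolate alkylation).
3. Enabling feature: the O–O bridge joins C6, a tertiary carbon flanked by the chain CH2 C7, to C3, which is β to C1 and next to the oxygenated quaternary C4; a C6–C7 epoxide and a C3 ketone can therefore take up the two oxygens of H2O2.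
4. Forward: the acyclic C1–C7 epoxy keto ester is built, the 1,2-dioxane closes first (step 6), C3 is reduced, the γ-lactone closes (step 9), and the C8–C16 chain is joined last by two olefinations.
5. Stereochemistry: C4 from (S)-lactic acid (alkylation with retention through the pivalaldehyde acetal), C6 from (S)-2-methylglycidol with one inversion in the perhydrolysis, C3 by axial hydride delivery to the ring cation under control of C4 and C6, both alkenes E from the HWE step.

Key step: step 6

Assumption: the C3 anomers of 14 and 15 are carried on together because C3 is re-set in step 8; the compounds marked as starting materials are taken as purchasable.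

Step 1
Reactants: 1 (S)-lactic acid; 2 pivalaldehyde
Product: 3 (2S,5S)-2-tert-butyl-5-methyl-1,3-dioxolan-4-one
Conditions: TsOH·H2O (cat.), H2SO4 (cat.), pentane, reflux, Dean–Stark; recrystallise at −78 °C
Reagents that add atoms: none
Why: Acid-catalysed acetalisation with azeotropic water removal should give mainly the cis acetal, purified by cold crystallisation; the new acetal centre (2S) is set by the lactate centre and stores its configuration.

Step 2
Reactants: 4 (S)-2-methylglycidol
Product: 5 [(2R)-2-methyloxiran-2-yl]methyl trifluoromethanesulfonate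
Conditions: Tf2O, 2,6-lutidine, CH2Cl2, −78 °C; cold work-up, used at once
Reagents that add atoms: trifluoromethanesulfonic anhydride, O=S(=O)(OS(=O)(=O)C(F)(F)F)C(F)(F)F
Why: O-sulfonylation of the primary alcohol with a hindered base leaves the stereocentre untouched; the descriptor changes from S to R only because the sulfonate raises the CIP rank of the exocyclic CH2.

Step 3
Reactants: 3 dioxolanone; 5 epoxy triflate
Product: 7 (2S,5R)-2-tert-butyl-5-methyl-5-{[(2S)-2-methyloxiran-2-yl]methyl}-1,3-dioxolan-4-one, via dioxolanone lithium enolate 6 (not isolated)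
Conditions: LDA, THF, −78 °C; then 5, DMPU, −78 → −40 °C
Reagents that add atoms: none
Why: Enolate alkylation under self-regeneration of the stereocentre: the electrophile enters anti to the tert-butyl group, so the new C4–C5 bond replaces the lactate C–H with retention (5R), and direct SN2 displacement of the primary triflate keeps the oxirane configuration.

Step 4
Reactants: 7 alkylated dioxolanone; 8 tert-butyl acetate
Product: 10 tert-butyl (4R)-4-hydroxy-4-methyl-5-[(2S)-2-methyloxiran-2-yl]-3-oxopentanoate, via tert-butyl acetate lithium enolate 9 (not isolated)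
Conditions: 8 (3 equiv), LDA (3 equiv), THF, −78 °C; then 7, −78 → −30 °C; aq NH4Cl at −78 °C
Reagents that add atoms: none
Why: Crossed Claisen acylation: the ester enolate adds to the activated acylal carbonyl and the adduct collapses with loss of pivalaldehyde to the γ-hydroxy β-keto ester; the quaternary C4 cannot epimerise and the tert-butyl ester slows tetronate closure.

Step 5
Reactants: 10 hydroxy keto ester
Product: 11 tert-butyl (4R)-4-methyl-5-[(2S)-2-methyloxiran-2-yl]-3-oxo-4-[(triethylsilyl)oxy]pentanoate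
Conditions: TESCl, imidazole, DMAP (cat.), DMF, rt
Reagents that add atoms: chlorotriethylsilane, CC[Si](Cl)(CC)CC
Why: Silylation of the tertiary α-ketol hydroxyl under mild basic conditions that leave the epoxide and the β-keto ester intact; the silyl ether blocks tetronate formation and attack of the C4 oxygen on the epoxide in step 6.

Step 6
Reactants: 11 silylated epoxy keto ester; 12 hydrogen peroxide
Product: 14 tert-butyl 2-[(4R,6R)-3-hydroxy-6-(hydroxymethyl)-4,6-dimethyl-4-[(triethylsilyl)oxy]-1,2-dioxan-3-yl]acetate (C3 anomers), via hydroperoxy keto ester 13 (not isolated)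
Conditions: H2O2 (dried ethereal solution, ca. 10 equiv), H3PMo12O40·xH2O (5 mol %), Et2O, 0 °C → rt
Reagents that add atoms: none
Why: The Mo(VI)-peroxo heteropoly acid activates the 2,2-disubstituted oxirane and H2O2 attacks the tertiary carbon C6 opposite the breaking C–O bond (borderline SN2, inversion) to give the β-hydroxy hydroperoxide 13, whose OOH group then adds to the C3 ketone, made electrophilic by the flanking ester and silyloxy carbon, to give the cyclic hemiperketal. The closest known reactions are the phosphomolybdic acid-catalysed perhydrolysis of epoxides in ethereal H2O2 and the spontaneous closure of δ-hydroperoxy ketones to 1,2-dioxan-3-ols. The 1,2-dioxane closes by 6-exo-trig addition of the hydroperoxide oxygen to the carbonyl carbon. The C6 stereocentre (6R at this stage) is controlled by the epoxide configuration through stereospecific inversion, while C3 forms as an anomer mixture that is erased in step 8. The step needs attack at C6 and not C7, and perhydrolysis faster than 5-exo capture of the epoxide by the C3 carbonyl oxygen: the tertiary centre directs the regiochemistry, the large excess of H2O2 in a non-ionising ether together with the electron-poor, hindered carbonyl disfavours internal capture and a free cation, and the TES ether keeps the C4 oxygen out of play.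

Step 7
Reactants: 14 hemiperketal
Product: 15 tert-butyl 2-[(4R,6R)-6-{[(tert-butyldimethylsilyl)oxy]methyl}-3-hydroxy-4,6-dimethyl-4-[(triethylsilyl)oxy]-1,2-dioxan-3-yl]acetate (C3 anomers)
Conditions: TBSCl, imidazole, CH2Cl2, 0 °C
Reagents that add atoms: tert-butyl(chloro)dimethylsilane, CC(C)(C)[Si](C)(C)Cl
Why: Selective silylation of the primary hydroxyl (the tertiary hemiperketal OH is inert) keeps the C7 oxygen from bridging to C3 when the ring cation is formed in step 8.

Step 8
Reactants: 15 protected hemiperketal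
Product: 16 tert-butyl 2-[(3R,4R,6R)-6-{[(tert-butyldimethylsilyl)oxy]methyl}-4,6-dimethyl-4-[(triethylsilyl)oxy]-1,2-dioxan-3-yl]acetate
Conditions: Et3SiH (5 equiv), TMSOTf (0.2 equiv), CH2Cl2, −78 °C
Reagents that add atoms: none
Why: Ionic hydrogenation of a peroxy hemiketal through its peroxycarbenium ion: hydride is expected to add axially, anti to the pseudoaxial C4–O bond (polar Felkin–Anh sense), to the half-chair that keeps both ring methyl groups equatorial, which places H-3 cis to the C4 methyl (3R) and the acetate arm cis to the C4 oxygen.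

Step 9
Reactants: 16 dioxane ester
Product: 18 (3R,4aR,7aR)-3-(hydroxymethyl)-3,4a-dimethyl-3,4,4a,7a-tetrahydrofuro[3,2-c][1,2]dioxin-6(7H)-one, via dihydroxy acid 17 (not isolated)
Conditions: TFA–CH2Cl2 1:4, 0 °C → rt; then NaHCO3, aq MeOH
Reagents that add atoms: none
Why: Acidolysis removes the tert-butyl ester (as isobutene) and both silyl ethers, and the cis-disposed C4 hydroxyl and C1 acid should close the γ-lactone by acid-catalysed lactonisation; no stereocentre is touched and dialkyl peroxides tolerate cold TFA.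

Step 10
Reactants: 18 hydroxymethyl peroxylactone
Product: 19 (3R,4aR,7aR)-3,4a-dimethyl-6-oxo-3,4,4a,6,7,7a-hexahydrofuro[3,2-c][1,2]dioxine-3-carbaldehyde
Conditions: Dess–Martin periodinane, NaHCO3, CH2Cl2, rt
Reagents that add atoms: none
Why: Dess–Martin oxidation of the primary alcohol under buffered, non-basic conditions that spare the peroxide; the α-quaternary aldehyde cannot enolise.

Step 11
Reactants: 20 (6-bromohexyloxy)(tert-butyl)dimethylsilane; 21 triphenylphosphine
Product: 22 [6-(tert-butyldimethylsilyloxy)hexyl]triphenylphosphonium bromide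
Conditions: PPh3, MeCN, reflux
Reagents that add atoms: none
Why: SN2 quaternisation of triphenylphosphine by a primary bromide.

Step 12
Reactants: 19 aldehyde; 22 phosphonium bromide
Product: 24 (3R,4aR,7aR)-3-[(1Z)-7-{[tert-butyl(dimethyl)silyl]oxy}hept-1-en-1-yl]-3,4a-dimethyl-3,4,4a,7a-tetrahydrofuro[3,2-c][1,2]dioxin-6(7H)-one, via phosphonium ylide 23 (not isolated)
Conditions: 22, NaHMDS, THF, 0 °C; then 19 at −78 °C, −78 → 0 °C
Reagents that add atoms: none
Why: Wittig olefination of a non-enolisable aldehyde with a salt-free unstabilised ylide (Z-alkene expected, geometry irrelevant); carbonyl addition at −78 °C should outrun deprotonation α to the lactone.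

Step 13
Reactants: 24 alkene
Product: 25 (3S,4aR,7aR)-3-(7-{[tert-butyl(dimethyl)silyl]oxy}heptyl)-3,4a-dimethyl-3,4,4a,7a-tetrahydrofuro[3,2-c][1,2]dioxin-6(7H)-one
Conditions: KO2C–N=N–CO2K (excess), AcOH, MeOH–CH2Cl2, 0 °C → rt
Reagents that add atoms: none
Why: Diimide reduction delivers H2 to the disubstituted alkene by concerted syn transfer and does not cleave O–O bonds, unlike catalytic hydrogenation; the C6 descriptor changes to S only through CIP ranking.

Step 14
Reactants: 25 silyl ether
Product: 26 (3S,4aR,7aR)-3-(7-hydroxyheptyl)-3,4a-dimethyl-3,4,4a,7a-tetrahydrofuro[3,2-c][1,2]dioxin-6(7H)-one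
Conditions: HF·pyridine, pyridine, THF, 0 °C → rt
Reagents that add atoms: none
Why: Fluoride-mediated desilylation of the primary TBS ether under buffered acidic conditions compatible with the lactone and the peroxide.

Step 15
Reactants: 26 alcohol
Product: 27 7-[(3S,4aR,7aR)-3,4a-dimethyl-6-oxo-3,4,4a,6,7,7a-hexahydrofuro[3,2-c][1,2]dioxin-3-yl]heptanal
Conditions: Dess–Martin periodinane, NaHCO3, CH2Cl2, rt
Reagents that add atoms: none
Why: Dess–Martin oxidation of a primary alcohol to the aldehyde without base or over-oxidation.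

Step 16
Reactants: 27 aldehyde; 28 diethyl [(2E)-3-phenylprop-2-en-1-yl]phosphonate
Product: 30 plakortolide Q, via lithiated phosphonate 29 (not isolated)
Conditions: 28, LiHMDS, THF, −78 °C; then 27, −78 → 0 °C
Reagents that add atoms: none
Why: Horner–Wadsworth–Emmons olefination: the lithiated cinnamyl phosphonate adds through its α-carbon and eliminates to the E alkene, so the (7E,9E)-diene should result with the cinnamyl geometry retained; addition at −78 °C is expected to outpace deprotonation of the lactone.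

**Compound list**
1 | (S)-lactic acid | C[C@H](O)C(=O)O | starting material
2 | pivalaldehyde | CC(C)(C)C=O | starting material
3 | (2S,5S)-2-tert-butyl-5-methyl-1,3-dioxolan-4-one | C[C@@H]1O[C@H](C(C)(C)C)OC1=O | intermediate
4 | (S)-2-methylglycidol, [(2S)-2-methyloxiran-2-yl]methanol | C[C@]1(CO)CO1 | starting material
5 | [(2R)-2-methyloxiran-2-yl]methyl trifluoromethanesulfonate | C[C@]1(COS(=O)(=O)C(F)(F)F)CO1 | intermediate
6 | lithium (2S)-2-tert-butyl-5-methyl-1,3-dioxol-4-olate (enolate of 3, not isolated) | CC1=C(O[Li])O[C@@H](C(C)(C)C)O1 | intermediate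
7 | (2S,5R)-2-tert-butyl-5-methyl-5-{[(2S)-2-methyloxiran-2-yl]methyl}-1,3-dioxolan-4-one | C[C@]1(C[C@@]2(C)CO2)O[C@H](C(C)(C)C)OC1=O | intermediate
8 | tert-butyl acetate | CC(=O)OC(C)(C)C | starting material
9 | lithium 1-tert-butoxyethen-1-olate (enolate of 8, not isolated) | C=C(O[Li])OC(C)(C)C | intermediate
10 | tert-butyl (4R)-4-hydroxy-4-methyl-5-[(2S)-2-methyloxiran-2-yl]-3-oxopentanoate | CC(C)(C)OC(=O)CC(=O)[C@](C)(O)C[C@@]1(C)CO1 | intermediate
11 | tert-butyl (4R)-4-methyl-5-[(2S)-2-methyloxiran-2-yl]-3-oxo-4-[(triethylsilyl)oxy]pentanoate | CC(C)(C)OC(=O)CC(=O)[C@](C)(O[Si](CC)(CC)CC)C[C@@]1(C)CO1 | intermediate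
12 | hydrogen peroxide | OO | starting material
13 | tert-butyl (4R,6R)-6-hydroperoxy-7-hydroxy-4,6-dimethyl-3-oxo-4-[(triethylsilyl)oxy]heptanoate (not isolated) | CC(C)(C)OC(=O)CC(=O)[C@](C)(O[Si](CC)(CC)CC)C[C@](C)(CO)OO | intermediate
14 | tert-butyl 2-[(4R,6R)-3-hydroxy-6-(hydroxymethyl)-4,6-dimethyl-4-[(triethylsilyl)oxy]-1,2-dioxan-3-yl]acetate (C3 anomers) | OC[C@@]1(C)C[C@@](C)(O[Si](CC)(CC)CC)C(O)(CC(=O)OC(C)(C)C)OO1 | intermediate
15 | tert-butyl 2-[(4R,6R)-6-{[(tert-butyldimethylsilyl)oxy]methyl}-3-hydroxy-4,6-dimethyl-4-[(triethylsilyl)oxy]-1,2-dioxan-3-yl]acetate (C3 anomers) | CC(C)(C)[Si](C)(C)OC[C@@]1(C)C[C@@](C)(O[Si](CC)(CC)CC)C(O)(CC(=O)OC(C)(C)C)OO1 | intermediate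
16 | tert-butyl 2-[(3R,4R,6R)-6-{[(tert-butyldimethylsilyl)oxy]methyl}-4,6-dimethyl-4-[(triethylsilyl)oxy]-1,2-dioxan-3-yl]acetate | CC(C)(C)[Si](C)(C)OC[C@@]1(C)C[C@@](C)(O[Si](CC)(CC)CC)[C@@H](CC(=O)OC(C)(C)C)OO1 | intermediate
17 | 2-[(3R,4R,6R)-4-hydroxy-6-(hydroxymethyl)-4,6-dimethyl-1,2-dioxan-3-yl]acetic acid (not isolated) | OC[C@@]1(C)C[C@@](C)(O)[C@@H](CC(=O)O)OO1 | intermediate
18 | (3R,4aR,7aR)-3-(hydroxymethyl)-3,4a-dimethyl-3,4,4a,7a-tetrahydrofuro[3,2-c][1,2]dioxin-6(7H)-one | OC[C@@]1(C)C[C@@]2(C)OC(=O)C[C@H]2OO1 | intermediate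
19 | (3R,4aR,7aR)-3,4a-dimethyl-6-oxo-3,4,4a,6,7,7a-hexahydrofuro[3,2-c][1,2]dioxine-3-carbaldehyde | O=C[C@@]1(C)C[C@@]2(C)OC(=O)C[C@H]2OO1 | intermediate
20 | (6-bromohexyloxy)(tert-butyl)dimethylsilane | CC(C)(C)[Si](C)(C)OCCCCCCBr | starting material
21 | triphenylphosphine | c1ccc(cc1)P(c1ccccc1)c1ccccc1 | starting material
22 | [6-(tert-butyldimethylsilyloxy)hexyl]triphenylphosphonium bromide | CC(C)(C)[Si](C)(C)OCCCCCC[P+](c1ccccc1)(c1ccccc1)c1ccccc1.[Br-] | intermediate
23 | [6-(tert-butyldimethylsilyloxy)hexylidene]triphenylphosphorane (not isolated) | CC(C)(C)[Si](C)(C)OCCCCCC=P(c1ccccc1)(c1ccccc1)c1ccccc1 | intermediate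
24 | (3R,4aR,7aR)-3-[(1Z)-7-{[tert-butyl(dimethyl)silyl]oxy}hept-1-en-1-yl]-3,4a-dimethyl-3,4,4a,7a-tetrahydrofuro[3,2-c][1,2]dioxin-6(7H)-one | CC(C)(C)[Si](C)(C)OCCCCC/C=C\[C@@]1(C)C[C@@]2(C)OC(=O)C[C@H]2OO1 | intermediate
25 | (3S,4aR,7aR)-3-(7-{[tert-butyl(dimethyl)silyl]oxy}heptyl)-3,4a-dimethyl-3,4,4a,7a-tetrahydrofuro[3,2-c][1,2]dioxin-6(7H)-one | CC(C)(C)[Si](C)(C)OCCCCCCC[C@@]1(C)C[C@@]2(C)OC(=O)C[C@H]2OO1 | intermediate
26 | (3S,4aR,7aR)-3-(7-hydroxyheptyl)-3,4a-dimethyl-3,4,4a,7a-tetrahydrofuro[3,2-c][1,2]dioxin-6(7H)-one | OCCCCCCC[C@@]1(C)C[C@@]2(C)OC(=O)C[C@H]2OO1 | intermediate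
27 | 7-[(3S,4aR,7aR)-3,4a-dimethyl-6-oxo-3,4,4a,6,7,7a-hexahydrofuro[3,2-c][1,2]dioxin-3-yl]heptanal | O=CCCCCCC[C@@]1(C)C[C@@]2(C)OC(=O)C[C@H]2OO1 | intermediate
28 | diethyl [(2E)-3-phenylprop-2-en-1-yl]phosphonate | CCOP(=O)(OCC)C/C=C/c1ccccc1 | starting material
29 | lithium salt of the α-carbanion of 28 (not isolated) | [Li+].CCOP(=O)(OCC)[CH-]/C=C/c1ccccc1 | intermediate
30 | plakortolide Q, (3S,4aR,7aR)-3,4a-dimethyl-3-[(7E,9E)-10-phenyldeca-7,9-dien-1-yl]-3,4,4a,7a-tetrahydrofuro[3,2-c][1,2]dioxin-6(7H)-one | C[C@]1(CCCCCC/C=C/C=C/c2ccccc2)C[C@@]2(C)OC(=O)C[C@H]2OO1 | target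

**Count and risks**
Total step count: 16. Longest linear sequence: 14 steps (1, 3–10, 12–16) from (S)-lactic acid; steps 2 and 11 are side branches.

Step 8 is the least secure. Facial selectivity of the hydride transfer may be poor, because the flipped half-chair with the C4 methyl pseudoaxial would lead hydride to the other face of C3. The cation may also lose H-2 or undergo Criegee-type O–O heterolysis before it is reduced. The fallback uses no hydride at C3: the C3–O bond is formed last, on a butenolide, where the tether through C4 allows only the cis ring fusion. It sets out from 7. DIBAL-H at −78 °C should give the lactol F1. Olefination with methyl (triphenylphosphoranylidene)acetate in MeOH (Z-favouring for α-oxygenated aldehydes, with release of pivalaldehyde) should give the (Z)-hydroxy enoate F2, which lactonises to the epoxy butenolide F3. Perhydrolysis under the conditions of step 6 should give the hydroperoxide F4; no carbonyl oxygen can reach C6 in this substrate. After H2O2 is washed out, catalytic Et2NH in CF3CH2OH should close the 1,2-dioxane by intramolecular oxa-Michael addition. This comes back to the route at 18 and bypasses steps 4–9.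

Step 6 may fail by internal capture of the acid-activated epoxide by the C3 carbonyl or enol oxygen (5-exo) before H2O2 arrives, by ionisation at C6 with loss of configuration, or by loss of the TES group followed by tetronate closure. The fallback takes the carbonyl out of reach before perhydrolysis and forms C3–O by conjugate addition. It sets out from 11. NaBH4 in MeOH at −20 °C should give the β-hydroxy ester F5. MsCl and Et3N should give the mesylate F6, and DBU the (E)-enoate F7. Perhydrolysis as in step 6 should then give the hydroperoxide F8. Et2NH in CF3CH2OH should induce 6-exo oxa-Michael closure through the chair that keeps both ring methyl groups equatorial, giving the dioxane acetate F9. TFA as in step 9 returns to the route at 18.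

Step 3 may fail by self-condensation of the thermally labile enolate before the hindered triflate is consumed, or by attack at the oxirane CH2 followed by re-closure, which would erode the configuration at C6. The fallback brings in C5–C7 as an allyl unit and makes the epoxide afterwards under catalyst control. It sets out from 3. Alkylation of the enolate with 3-bromo-2-methylpropene should give the methallyl dioxolanone F10. Acylation with 9 as in step 4 should give the alkene hydroxy keto ester F11. Hydroxyl-directed asymmetric epoxidation of this homoallylic tertiary alcohol (tungsten–bishydroxamic acid catalyst, aqueous H2O2), with the ligand enantiomer chosen for the (S)-oxirane, returns to the route at 10.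

**Further compounds**
F1 | step 8 | (2S,5R)-2-tert-butyl-5-methyl-5-{[(2S)-2-methyloxiran-2-yl]methyl}-1,3-dioxolan-4-ol (C4 epimers) | C[C@]1(C[C@@]2(C)CO2)O[C@H](C(C)(C)C)OC1O
F2 | step 8 | methyl (2Z,4R)-4-hydroxy-4-methyl-5-[(2S)-2-methyloxiran-2-yl]pent-2-enoate | COC(=O)/C=C\[C@](C)(O)C[C@@]1(C)CO1
F3 | step 8 | (5R)-5-methyl-5-{[(2S)-2-methyloxiran-2-yl]methyl}furan-2(5H)-one | C[C@]1(C[C@@]2(C)CO2)OC(=O)C=C1
F4 | step 8 | (5R)-5-[(2R)-2-hydroperoxy-3-hydroxy-2-methylpropyl]-5-methylfuran-2(5H)-one | C[C@]1(C[C@](C)(CO)OO)OC(=O)C=C1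
F5 | step 6 | tert-butyl (4R)-3-hydroxy-4-methyl-5-[(2S)-2-methyloxiran-2-yl]-4-[(triethylsilyl)oxy]pentanoate (C3 epimers) | CC(C)(C)OC(=O)CC(O)[C@](C)(O[Si](CC)(CC)CC)C[C@@]1(C)CO1
F6 | step 6 | tert-butyl (4R)-4-methyl-3-[(methylsulfonyl)oxy]-5-[(2S)-2-methyloxiran-2-yl]-4-[(triethylsilyl)oxy]pentanoate (C3 epimers) | CC(C)(C)OC(=O)CC(OS(C)(=O)=O)[C@](C)(O[Si](CC)(CC)CC)C[C@@]1(C)CO1
F7 | step 6 | tert-butyl (2E,4R)-4-methyl-5-[(2S)-2-methyloxiran-2-yl]-4-[(triethylsilyl)oxy]pent-2-enoate | CC(C)(C)OC(=O)/C=C/[C@](C)(O[Si](CC)(CC)CC)C[C@@]1(C)CO1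
F8 | step 6 | tert-butyl (2E,4R,6R)-6-hydroperoxy-7-hydroxy-4,6-dimethyl-4-[(triethylsilyl)oxy]hept-2-enoate | CC(C)(C)OC(=O)/C=C/[C@](C)(O[Si](CC)(CC)CC)C[C@](C)(CO)OO
F9 | step 6 | tert-butyl 2-[(3R,4R,6R)-6-(hydroxymethyl)-4,6-dimethyl-4-[(triethylsilyl)oxy]-1,2-dioxan-3-yl]acetate | OC[C@@]1(C)C[C@@](C)(O[Si](CC)(CC)CC)[C@@H](CC(=O)OC(C)(C)C)OO1
F10 | step 3 | (2S,5R)-2-tert-butyl-5-methyl-5-(2-methylprop-2-en-1-yl)-1,3-dioxolan-4-one | C[C@]1(CC(C)=C)O[C@H](C(C)(C)C)OC1=O
F11 | step 3 | tert-butyl (4R)-4-hydroxy-4,6-dimethyl-3-oxohept-6-enoate | CC(C)(C)OC(=O)CC(=O)[C@](C)(O)CC(C)=C
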